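**Retrosynthetic overview**

1. Last bond: C5–CHO of ring A, by Rieche formylation of the only aromatic C–H bond left in the depside (ring B is hexasubstituted).
2. Depside ester bond C4(ring B)–O–C(=O)–C1(ring A): trifluoroacetic anhydride esterification of the ring B phenol with 2,4-bis(benzyloxy)-3,6-dimethylbenzoic acid, made from methyl 2,4-dihydroxy-3,6-dimethylbenzoate.
3. Feature on which the route rests: ring B (C1 CO2CH3, C2 OCH3, C3 CH3, C4 O-acyl, C5 CH3, C6 CH3) is 2,3,6-trimethylphenol with a carboxyl carbon para to the phenol oxygen and one more oxygen at C2, the single unsubstituted position, which lies ortho to that carboxyl.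
4. The C2–O bond of ring B is therefore made by carboxylate-directed, palladium-catalysed C–H hydroxylation of 4-(benzyloxy)-2,3,5-trimethylbenzoic acid, which comes from 2,3,6-trimethylphenol by para bromination, O-benzylation and bromine–lithium exchange/CO2.
5. No ring is formed; both benzene rings are bought. Ring B is completed first (steps 1–6), ring A is protected in parallel (steps 7–8), then coupling, debenzylation and formylation follow (steps 9–11).

Key step: step 4

Remark: ring A is numbered from its carboxyl carbon (C1; C2-OH, C3-CH3, C4-OH, C5-CHO, C6-CH3) and ring B from its ester-bearing carbon (C1); the target has no stereocenter, so no stereocontrol is needed.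

**Route**

Step 1
Reactants: 1 2,3,6-trimethylphenol
Product: 2 4-bromo-2,3,6-trimethylphenol
Conditions: Br2 (1.0 equiv), AcOH, 15 °C to rt
Reagents that add atoms: bromine, BrBr
Why: Electrophilic aromatic bromination should go para to the hydroxyl, because both ortho positions carry methyl groups and the only other free position is meta to the oxygen.

Step 2
Reactants: 2 4-bromo-2,3,6-trimethylphenol
Product: 3 benzyl 4-bromo-2,3,6-trimethylphenyl ether
Conditions: BnBr, K2CO3, DMF, rt to 50 °C
Reagents that add atoms: benzyl bromide, BrCc1ccccc1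
Why: Williamson ether synthesis of the phenoxide with a reactive benzylic bromide, which tolerates the two flanking methyl groups.

Step 3
Reactants: 3 benzyl 4-bromo-2,3,6-trimethylphenyl ether
Product: 5 4-(benzyloxy)-2,3,5-trimethylbenzoic acid, via aryllithium 4 (not isolated)
Conditions: n-BuLi, THF, −78 °C; CO2 (dry gas), −78 °C to rt; aq. HCl
Reagents that add atoms: carbon dioxide, O=C=O
Why: Bromine–lithium exchange is fast at −78 °C and the aryllithium is trapped by CO2 (carboxylation of an organolithium), which places the carboxyl carbon para to the benzylated oxygen where the bromine stood.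

Step 4
Reactants: 5 4-(benzyloxy)-2,3,5-trimethylbenzoic acid
Product: 7 4-(benzyloxy)-2-hydroxy-3,5,6-trimethylbenzoic acid, via five-membered aryl palladacycle 6 (not isolated)
Conditions: Pd(OAc)2 (10 mol%), KOAc (2 equiv), 1,4-benzoquinone (1 equiv), O2 (1 atm), DMA, 115 °C; then aq. HCl
Reagents that add atoms: dioxygen, O=O
Why: The potassium carboxylate of 5 binds divalent palladium and delivers it to the only aromatic C–H bond (C6 of 5, which becomes C2 of ring B), where acetate-assisted concerted metalation–deprotonation gives the five-membered aryl palladacycle 6; dioxygen then oxygenates the aryl–palladium bond and protonolysis releases the salicylate and the divalent palladium catalyst, with benzoquinone serving as a promoting ligand that the net equation does not consume. The closest known reaction type is the carboxylate-directed ortho C–H hydroxylation of benzoic acids with Pd(OAc)2, KOAc, benzoquinone and O2, which accepts a methyl group next to the carboxyl. No ring is closed in the product (the palladacycle is only a transient chelate) and no stereocenter is formed. The selectivity needed is aryl C6–H over the benzylic C–H bonds of the C2 methyl group and of the benzyl ether; the five-membered aryl palladacycle should form faster than the six-membered benzylic one, and with five ring positions filled the carboxyl can direct only to C6, so the new hydroxyl is distinct from the benzylated C4 oxygen from the moment it is made. The C5 methyl group beside the reacting C–H bond slows metalation, so the risk of the route sits here.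

Step 5
Reactants: 7 4-(benzyloxy)-2-hydroxy-3,5,6-trimethylbenzoic acid
Product: 8 methyl 4-(benzyloxy)-2-methoxy-3,5,6-trimethylbenzoate
Conditions: MeI (4 equiv), K2CO3 (4 equiv), DMF, 50 °C
Reagents that add atoms: iodomethane, CI
Why: SN2 O-methylation of both the carboxylate and the hydrogen-bonded phenoxide (Williamson-type alkylation) esterifies the di-ortho-substituted acid without any attack at its hindered carbonyl carbon.

Step 6
Reactants: 8 methyl 4-(benzyloxy)-2-methoxy-3,5,6-trimethylbenzoate
Product: 9 methyl 4-hydroxy-2-methoxy-3,5,6-trimethylbenzoate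
Conditions: H2 (1 atm), 10% Pd/C, EtOAc, rt
Reagents that add atoms: none
Why: Catalytic hydrogenolysis cleaves the benzyl aryl ether and leaves the methyl ester and methyl ether untouched, freeing only the C4 hydroxyl.

Step 7
Reactants: 10 methyl 2,4-dihydroxy-3,6-dimethylbenzoate
Product: 11 methyl 2,4-bis(benzyloxy)-3,6-dimethylbenzoate
Conditions: BnBr (2.5 equiv), K2CO3 (3 equiv), DMF, 70 °C
Reagents that add atoms: benzyl bromide, BrCc1ccccc1
Why: Double Williamson ether synthesis, with heating so that the C2 hydroxyl, which is hydrogen-bonded to the ester, is also alkylated.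

Step 8
Reactants: 11 methyl 2,4-bis(benzyloxy)-3,6-dimethylbenzoate
Product: 12 2,4-bis(benzyloxy)-3,6-dimethylbenzoic acid
Conditions: KOH, DMSO/H2O (4:1), 90 °C; then aq. HCl, 0 °C
Reagents that add atoms: potassium hydroxide, [K+].[OH-]
Why: Saponification of the di-ortho-substituted methyl ester should proceed with the poorly solvated, strongly nucleophilic hydroxide of the KOH/DMSO system, under which benzyl aryl ethers are stable.

Step 9
Reactants: 12 2,4-bis(benzyloxy)-3,6-dimethylbenzoic acid; 9 methyl 4-hydroxy-2-methoxy-3,5,6-trimethylbenzoate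
Product: 14 methyl 4-{[2,4-bis(benzyloxy)-3,6-dimethylbenzoyl]oxy}-2-methoxy-3,5,6-trimethylbenzoate, via mixed trifluoroacetic anhydride 13 (not isolated)
Conditions: (CF3CO)2O (4 equiv), toluene, rt
Reagents that add atoms: none
Why: Trifluoroacetic anhydride converts the acid into a mixed anhydride that ionises toward an acylium ion stabilised by the ortho and para benzyloxy groups, a slim linear electrophile that should acylate even the phenol flanked by two methyl groups (mixed-anhydride esterification of a hindered acid).

Step 10
Reactants: 14 methyl 4-{[2,4-bis(benzyloxy)-3,6-dimethylbenzoyl]oxy}-2-methoxy-3,5,6-trimethylbenzoate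
Product: 15 methyl 4-[(2,4-dihydroxy-3,6-dimethylbenzoyl)oxy]-2-methoxy-3,5,6-trimethylbenzoate
Conditions: H2 (1 atm), 10% Pd/C, EtOAc, rt
Reagents that add atoms: none
Why: Hydrogenolysis removes both benzyl ethers under neutral conditions that leave the aryl ester link, the methyl ester and the methyl ether intact.

Step 11
Reactants: 15 methyl 4-[(2,4-dihydroxy-3,6-dimethylbenzoyl)oxy]-2-methoxy-3,5,6-trimethylbenzoate
Product: 17 methyl 4-[(5-formyl-2,4-dihydroxy-3,6-dimethylbenzoyl)oxy]-2-methoxy-3,5,6-trimethylbenzoate, via chloro(methoxy)methyl arene 16 (not isolated)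
Conditions: Cl2CHOMe (1.5 equiv), TiCl4 (3 equiv), CH2Cl2, −10 to 0 °C; then ice-cold 1 M HCl
Reagents that add atoms: dichloromethyl methyl ether, COC(Cl)Cl; water, O
Why: Rieche formylation, in which TiCl4-activated dichloromethyl methyl ether attacks C5 of ring A, the only aromatic C–H bond of the molecule and ortho to the titanium-bound C4 phenoxide and para to the C2 hydroxyl, after which aqueous acid hydrolyses the α-chloro ether to the aldehyde.

**Compound list**

1 | 2,3,6-trimethylphenol | Oc1c(C)ccc(C)c1C | starting material
2 | 4-bromo-2,3,6-trimethylphenol | Oc1c(C)cc(Br)c(C)c1C | intermediate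
3 | benzyl 4-bromo-2,3,6-trimethylphenyl ether | Cc1cc(Br)c(C)c(C)c1OCc1ccccc1 | intermediate
4 | [4-(benzyloxy)-2,3,5-trimethylphenyl]lithium (not isolated) | [Li]c1cc(C)c(OCc2ccccc2)c(C)c1C | intermediate
5 | 4-(benzyloxy)-2,3,5-trimethylbenzoic acid | Cc1cc(C(=O)O)c(C)c(C)c1OCc1ccccc1 | intermediate
6 | five-membered palladacycle of 5: divalent palladium bound to ring carbon C6 and to a carboxylate oxygen, further ligands not drawn (not isolated) | O=C1O[Pd]c2c1c(C)c(C)c(OCc1ccccc1)c2C | intermediate
7 | 4-(benzyloxy)-2-hydroxy-3,5,6-trimethylbenzoic acid | Cc1c(O)c(C(=O)O)c(C)c(C)c1OCc1ccccc1 | intermediate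
8 | methyl 4-(benzyloxy)-2-methoxy-3,5,6-trimethylbenzoate | COC(=O)c1c(C)c(C)c(OCc2ccccc2)c(C)c1OC | intermediate
9 | methyl 4-hydroxy-2-methoxy-3,5,6-trimethylbenzoate | COC(=O)c1c(C)c(C)c(O)c(C)c1OC | intermediate
10 | methyl 2,4-dihydroxy-3,6-dimethylbenzoate | COC(=O)c1c(C)cc(O)c(C)c1O | starting material
11 | methyl 2,4-bis(benzyloxy)-3,6-dimethylbenzoate | COC(=O)c1c(C)cc(OCc2ccccc2)c(C)c1OCc1ccccc1 | intermediate
12 | 2,4-bis(benzyloxy)-3,6-dimethylbenzoic acid | OC(=O)c1c(C)cc(OCc2ccccc2)c(C)c1OCc1ccccc1 | intermediate
13 | 2,4-bis(benzyloxy)-3,6-dimethylbenzoic trifluoroacetic anhydride (not isolated) | O=C(OC(=O)C(F)(F)F)c1c(C)cc(OCc2ccccc2)c(C)c1OCc1ccccc1 | intermediate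
14 | methyl 4-{[2,4-bis(benzyloxy)-3,6-dimethylbenzoyl]oxy}-2-methoxy-3,5,6-trimethylbenzoate | COC(=O)c1c(C)c(C)c(OC(=O)c2c(C)cc(OCc3ccccc3)c(C)c2OCc2ccccc2)c(C)c1OC | intermediate
15 | methyl 4-[(2,4-dihydroxy-3,6-dimethylbenzoyl)oxy]-2-methoxy-3,5,6-trimethylbenzoate | COC(=O)c1c(C)c(C)c(OC(=O)c2c(C)cc(O)c(C)c2O)c(C)c1OC | intermediate
16 | methyl 4-({5-[chloro(methoxy)methyl]-2,4-dihydroxy-3,6-dimethylbenzoyl}oxy)-2-methoxy-3,5,6-trimethylbenzoate, racemic at the transient CHCl carbon (not isolated) | COC(=O)c1c(C)c(C)c(OC(=O)c2c(C)c(C(Cl)OC)c(O)c(C)c2O)c(C)c1OC | intermediate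
17 | methyl 4-[(5-formyl-2,4-dihydroxy-3,6-dimethylbenzoyl)oxy]-2-methoxy-3,5,6-trimethylbenzoate (CNP0316552.0) | COC(=O)c1c(C)c(C)c(OC(=O)c2c(C)c(C=O)c(O)c(C)c2O)c(C)c1OC | target

**Step count**

Total step count: 11. Longest linear sequence: 9 steps (steps 1–6, then 9, 10 and 11); steps 7 and 8 form the parallel ring A branch.

**Steps most likely to fail**

Step 4. Metalation at a C–H bond wedged between the carboxylate and the C5 methyl group may be too slow. Benzylic oxidation under O2 at 115 °C (ring methyl groups, benzyl ether CH2) or protodecarboxylation of the electron-rich salicylate could then take over. The fallback sets out from 10, in which both ring B oxygens are already present and only the C5 methyl group is missing, and comes back to the route at 8. Selective benzylation of the non-chelated C4 hydroxyl (BnBr 1.05 equiv, K2CO3, acetone, reflux) should give methyl 4-(benzyloxy)-2-hydroxy-3,6-dimethylbenzoate F1. Methylation of the chelated C2 hydroxyl (MeI, K2CO3, DMF, 60 °C) should give methyl 4-(benzyloxy)-2-methoxy-3,6-dimethylbenzoate F2. Bromination at the only free ring position, ortho to the benzyloxy group (NBS, MeCN, 0 °C to rt), should give methyl 4-(benzyloxy)-5-bromo-2-methoxy-3,6-dimethylbenzoate F3. Suzuki–Miyaura methylation (methylboronic acid, Pd(OAc)2, SPhos, K3PO4, toluene/H2O, 100 °C) should then deliver 8.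

Step 9. Acyl transfer between a di-ortho-substituted acid and a di-ortho-methylated phenol may be slow, which would allow self-acylation of ring A at C5 by the acylium ion or acid-induced loss of benzyl groups. The fallback sets out from 12 and 9 and comes back at 14. It replaces the acidic mixed-anhydride activation made in the flask by a separately prepared acyl chloride that meets a preformed phenoxide under basic conditions. Acid 12 with oxalyl chloride and catalytic DMF in CH2Cl2 should give 2,4-bis(benzyloxy)-3,6-dimethylbenzoyl chloride F4. Phenol 9 with NaH in THF should give sodium 3-methoxy-4-(methoxycarbonyl)-2,5,6-trimethylphenolate F5. Combining the two in THF at 0 °C to rt should give 14.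

Step 11. The Lewis acid may cleave the depside ester or the methyl ether beside the ring B ester, or conversion may stay incomplete because the titanium-bound, acyl-deactivated ring A reacts slowly. The fallback sets out from 10 and 9 and comes back at 17; it installs the aldehyde before the ester bond and avoids benzyl groups, so no hydrogenolysis has to pass an aldehyde. Rieche formylation of 10 (Cl2CHOMe, TiCl4, CH2Cl2, 0 °C) at its only free position should give methyl 5-formyl-2,4-dihydroxy-3,6-dimethylbenzoate F6. Cleavage of the hindered methyl ester through the acylium ion (conc. H2SO4, 0 °C to rt, then ice water) should give 5-formyl-2,4-dihydroxy-3,6-dimethylbenzoic acid F7. In F7 both hydroxyls are tied up in hydrogen bonds to the neighbouring carbonyl groups, so direct condensation with 9 (DCC, toluene/Et2O, rt) should give 17.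

**Further compounds**

F1 | step 4 | methyl 4-(benzyloxy)-2-hydroxy-3,6-dimethylbenzoate | COC(=O)c1c(C)cc(OCc2ccccc2)c(C)c1O
F2 | step 4 | methyl 4-(benzyloxy)-2-methoxy-3,6-dimethylbenzoate | COC(=O)c1c(C)cc(OCc2ccccc2)c(C)c1OC
F3 | step 4 | methyl 4-(benzyloxy)-5-bromo-2-methoxy-3,6-dimethylbenzoate | COC(=O)c1c(C)c(Br)c(OCc2ccccc2)c(C)c1OC
F4 | step 9 | 2,4-bis(benzyloxy)-3,6-dimethylbenzoyl chloride | ClC(=O)c1c(C)cc(OCc2ccccc2)c(C)c1OCc1ccccc1
F5 | step 9 | sodium 3-methoxy-4-(methoxycarbonyl)-2,5,6-trimethylphenolate | [Na+].[O-]c1c(C)c(C)c(C(=O)OC)c(OC)c1C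
F6 | step 11 | methyl 5-formyl-2,4-dihydroxy-3,6-dimethylbenzoate | COC(=O)c1c(C)c(C=O)c(O)c(C)c1O
F7 | step 11 | 5-formyl-2,4-dihydroxy-3,6-dimethylbenzoic acid | OC(=O)c1c(C)c(C=O)c(O)c(C)c1O
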